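## Retrosynthetic overview

- Ring numbering used throughout: C1 = ketone carbon, C2 (heptenyl), C3 (CH2OH), C4 and C5 (carbinols), C6 (carries the butenoic acid chain). The enabling feature is that the C1 carbonyl oxygen and the C4 hydroxyl oxygen sit 1,4 across the C2=C3 double bond. The 4-hydroxycyclohex-2-enone is therefore a ring-opened 7-oxabicyclo[2.2.1]hept-5-ene ketal, i.e. a 2-oxygenated furan (O, C1–C4) plus a two-carbon alkene (C5=C6). The first two carbons of the C6 side chain can reach the C1 oxygen as a five-membered ring.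
- Key disconnection: C1–C6 and C4–C5 by a retro intramolecular furan Diels–Alder reaction. The precursor is a 2-alkoxy-3-bromofuran whose alkoxy group is O–CH2–CH2–CH=CH–OR* (Z; R* = (S)-1-(2,4,6-triisopropylphenyl)ethyl on the future C5 oxygen).
- After the cycloaddition: Suzuki–Miyaura coupling of the C2 bromide with an (R)-acetoxy E-alkenylboronate; ketal hydrolysis; side-chain alcohol to aldehyde to E-enoate (Wittig); one acid step removes auxiliary, tert-butyl ester and silyl ether.
- Ring order: furan (from 3,4-dibromofuran), then the oxa-bridged six-membered carbocycle and the fused tetrahydrofuran closed together in the cycloaddition, then both temporary heterocycles opened by hydrolysis to leave the cyclohexenone.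

Key step: step 12

Remark: the sense of induction by the 1-arylethyl auxiliary (S alcohol leading to the 4R,5S,6R series) rests on the s-trans, C–H-eclipsed conformer model given under step 12; the enantiomeric alcohol would be used if the sense proved opposite.

## Route

Step 1
Reactants: 1 3,4-dibromofuran
Product: 4 (4-bromofuran-3-yl)methanol, via (4-bromofuran-3-yl)lithium 2 (not isolated), via 4-bromofuran-3-carbaldehyde 3 (not isolated)
Conditions: n-BuLi (1.0 equiv), Et2O, −78 °C; DMF, −78 °C → rt; aq NH4Cl; crude aldehyde, NaBH4, MeOH, 0 °C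
Reagents that add atoms: N,N-dimethylformamide CN(C)C=O
Why: Bromine–lithium exchange of the symmetrical dibromide gives the monolithiated furan, which is formylated by DMF (Bouveault-type formylation), and the crude aldehyde is reduced by NaBH4; no stereocentre is formed.

Step 2
Reactants: 4 (4-bromofuran-3-yl)methanol
Product: 5 tert-butyl[(4-bromofuran-3-yl)methoxy]dimethylsilane
Conditions: TBSCl, imidazole, CH2Cl2, rt
Reagents that add atoms: tert-butyldimethylsilyl chloride CC(C)(C)[Si](C)(C)Cl
Why: Standard silylation of the primary alcohol; the silyl ether should survive base, organometallic and palladium chemistry and fall in the final acid step.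

Step 3
Reactants: 5 tert-butyl[(4-bromofuran-3-yl)methoxy]dimethylsilane
Product: 7 tert-butyl[(4-bromo-5-iodofuran-3-yl)methoxy]dimethylsilane, via 2-lithiofuran 6 (not isolated)
Conditions: LiN(i-Pr)2 (1.1 equiv), THF, −78 °C, 30 min; I2, −78 °C
Reagents that add atoms: iodine II
Why: Directed α-lithiation of the furan should occur at the α-position acidified by the adjacent bromine, and iodination of the lithio species gives the 2-iodo-3-bromo pattern; −78 °C suppresses halogen migration.

Step 4
Reactants: 8 (S)-1-(2,4,6-triisopropylphenyl)ethanol, 9 trichloroethene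
Product: 11 (S,E)-1,2-dichlorovinyl 1-(2,4,6-triisopropylphenyl)ethyl ether, via potassium alkoxide 10 (not isolated)
Conditions: KH, THF, 0 °C; then 9, −50 °C → rt
Reagents that add atoms: none
Why: Addition–elimination of the potassium alkoxide on trichloroethene (the established entry to 1,2-dichlorovinyl ethers) attaches the future C5–C6 unit to the chiral oxygen without touching the benzylic stereocentre.

Step 5
Reactants: 11 (S,E)-1,2-dichlorovinyl 1-(2,4,6-triisopropylphenyl)ethyl ether, 12 oxirane
Product: 14 4-[(1S)-1-(2,4,6-triisopropylphenyl)ethoxy]but-3-yn-1-ol, via lithium alkynyl ether 13 (not isolated)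
Conditions: n-BuLi (2.2 equiv), THF, −78 → −40 °C; then 12, DMPU, −78 °C → rt; aq NH4Cl
Reagents that add atoms: none
Why: Two equivalents of n-BuLi convert the dichlorovinyl ether into the lithium alkynyl ether (elimination, then chlorine–lithium exchange), which opens oxirane by SN2 alkylation to add the two-carbon tether.

Step 6
Reactants: 14 4-[(1S)-1-(2,4,6-triisopropylphenyl)ethoxy]but-3-yn-1-ol
Product: 15 (Z)-4-[(1S)-1-(2,4,6-triisopropylphenyl)ethoxy]but-3-en-1-ol
Conditions: H2 (1 atm), 5% Pd/BaSO4, quinoline, EtOAc, rt
Reagents that add atoms: none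
Why: Poisoned-catalyst semihydrogenation (Lindlar-type) of the ynol ether delivers hydrogen syn and so fixes the Z enol ether geometry that later makes the C5 and C6 substituents cis.

Step 7
Reactants: 16 (R)-2-methyloxirane, 17 but-3-en-1-ylmagnesium bromide
Product: 18 (R)-hept-6-en-2-ol
Conditions: CuI (10 mol%), THF, −30 → 0 °C; aq NH4Cl
Reagents that add atoms: none
Why: Copper-catalysed Grignard opening of the terminal epoxide at its unsubstituted carbon keeps the R configuration of the carbinol carbon bought with the epoxide.

Step 8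
Reactants: 18 (R)-hept-6-en-2-ol
Product: 19 (R)-hept-6-en-2-yl acetate
Conditions: Ac2O, pyridine, DMAP (cat.), CH2Cl2, rt
Reagents that add atoms: acetic anhydride CC(=O)OC(C)=O
Why: DMAP-catalysed acetylation installs the acetate of the target at the outset, since every later step should tolerate it.

Step 9
Reactants: 19 (R)-hept-6-en-2-yl acetate, 20 4,4,5,5-tetramethyl-2-vinyl-1,3,2-dioxaborolane
Product: 21 (R,E)-7-(4,4,5,5-tetramethyl-1,3,2-dioxaborolan-2-yl)hept-6-en-2-yl acetate
Conditions: second-generation Grubbs catalyst (3 mol%), CH2Cl2, 40 °C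
Reagents that add atoms: none
Why: Olefin cross-metathesis of the terminal alkene with the vinylboronate should give the E-alkenylboronate under thermodynamic control.

Step 10
Reactants: 22 tert-butyl 2-bromopropanoate
Product: 24 tert-butyl 2-(triphenyl-λ5-phosphanylidene)propanoate, via phosphonium bromide 23 (not isolated)
Conditions: PPh3, toluene, 80 °C; then aq NaOH, CH2Cl2, 0 °C
Reagents that add atoms: triphenylphosphine c1ccc(cc1)P(c1ccccc1)c1ccccc1
Why: Quaternisation of PPh3 by the α-bromo ester followed by deprotonation gives the stabilised ylide; the stereocentre of the racemic bromide is lost and irrelevant.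

Step 11
Reactants: 7 tert-butyl[(4-bromo-5-iodofuran-3-yl)methoxy]dimethylsilane, 15 (Z)-4-[(1S)-1-(2,4,6-triisopropylphenyl)ethoxy]but-3-en-1-ol
Product: 25 2-alkoxy-3-bromofuran (furan C2–O–CH2CH2–CH=CH–OR*, Z; C3 Br; C4 CH2OTBS)
Conditions: CuI (10 mol%), 3,4,7,8-tetramethyl-1,10-phenanthroline (20 mol%), Cs2CO3, toluene, 4 Å sieves, 70–80 °C
Reagents that add atoms: none
Why: Ullmann-type copper-catalysed C–O coupling of the primary alcohol should take place at the C–I bond in preference to the C–Br bond and gives the 2-alkoxyfuran without the C/O ambiguity of an enolate alkylation.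

Step 12
Reactants: 25 2-alkoxy-3-bromofuran
Product: 26 bridged ketal cycloadduct (7-oxabicyclo[2.2.1]hept-5-ene with a tetrahydrofuran fused across C1–C6; C5 ether and C6 CH2 both exo)
Conditions: toluene (0.01 M), solid K2CO3, base-washed glass, 90 °C, sealed tube
Reagents that add atoms: none
Why: Thermal intramolecular Diels–Alder reaction of the furan: the 2-alkoxy-3-bromofuran diene adds suprafacially to the tethered Z enol ether and forms C1–C6 and C4–C5 in one concerted, asynchronous [4+2] event. The closest known reaction type is the intramolecular furan Diels–Alder reaction of 2-heteroatom-substituted furans carrying a three-atom tether to an unactivated alkene, which a bromine on the furan ring accelerates and makes less reversible. Two rings close: the six-membered carbocycle (as the 7-oxabicyclo[2.2.1]hept-5-ene) by the [4+2] cycloaddition itself, and the tetrahydrofuran (O–CH2–CH2, fused at C1–C6) as the five-membered tether ring of the same cycloaddition. C5 and C6 are cis because the Z geometry is transferred suprafacially, both substituents are exo (cis to the oxygen bridge and hence to the C4 oxygen) because a three-atom tether from the bridgehead oxygen can reach only the exo position of C6, and C4 is fixed by the bridge. The absolute configuration should come from the (S)-1-arylethyl group on the enol oxygen: in the s-trans Z enol ether with its carbinol C–H eclipsing the vinyl C–H, the triisopropylphenyl ring covers one face and the furan adds to the methyl-side face. The step needs exo and π-facial selectivity (tether and auxiliary) and needs the bridged ketal to survive, which is why acid is excluded and the lowest workable temperature is used.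

Step 13
Reactants: 26 bridged ketal cycloadduct, 21 (R,E)-7-(4,4,5,5-tetramethyl-1,3,2-dioxaborolan-2-yl)hept-6-en-2-yl acetate
Product: 27 coupled bridged ketal (C2 now carries the (R,E)-6-acetoxyhept-1-enyl chain)
Conditions: Pd(OAc)2 (5 mol%), 2-dicyclohexylphosphino-2′,6′-dimethoxybiphenyl (SPhos, 10 mol%), K3PO4, THF/H2O (10:1), 50 °C
Reagents that add atoms: none
Why: Suzuki–Miyaura coupling at the strained bridge-alkene bromide should introduce the E-heptenyl chain with retention of alkene geometry, while the base-stable bridged ketal still masks the future β-hydroxy ketone.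

Step 14
Reactants: 27 coupled bridged ketal
Product: 28 (4R,5S,6R)-4-hydroxy-6-(2-hydroxyethyl)cyclohex-2-enone (C2 heptenyl acetate chain, C3 CH2OTBS, C5 OR*)
Conditions: pyridinium p-toluenesulfonate (0.2 equiv), acetone/H2O (10:1), 40 °C
Reagents that add atoms: water O
Why: Acid-catalysed ketal hydrolysis (ionisation assisted by the tetrahydrofuran oxygen and by relief of bicyclic strain) should release the C1 ketone in conjugation with C2=C3, the C4 hydroxyl and the side-chain primary alcohol without touching the C6 stereocentre.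

Step 15
Reactants: 28 4-hydroxy-6-(2-hydroxyethyl)cyclohexenone
Product: 29 6-(2-oxoethyl)cyclohexenone (aldehyde)
Conditions: 2,2,6,6-tetramethylpiperidin-1-oxyl (TEMPO, 10 mol%), PhI(OAc)2 (1.1 equiv), CH2Cl2, rt
Reagents that add atoms: none
Why: Oxoammonium-catalysed oxidation (TEMPO/PhI(OAc)2) is selective for the primary alcohol over the hindered secondary allylic C4 hydroxyl and stops at the aldehyde.

Step 16
Reactants: 29 6-(2-oxoethyl)cyclohexenone, 24 tert-butyl 2-(triphenyl-λ5-phosphanylidene)propanoate
Product: 30 tert-butyl (E)-2-methylbut-2-enoate 30 (fully protected pestallic acid J)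
Conditions: CH2Cl2, rt → 40 °C
Reagents that add atoms: none
Why: Wittig olefination with the stabilised α-branched ylide should react only at the aldehyde and give the E-trisubstituted enoate under non-basic conditions that leave C6 untouched.

Step 17
Reactants: 30 protected pestallic acid J
Product: 31 pestallic acid J
Conditions: CF3CO2H/CH2Cl2/H2O (9:9:2), 0 °C → rt
Reagents that add atoms: none
Why: Acidolysis should cleave the benzylic C–O bond of the auxiliary by an SN1 path (the C5–O bond and its configuration stay), the tert-butyl ester and the silyl ether in one operation, while the secondary acetate is stable to acid.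

## Compound list

1 | 3,4-dibromofuran | Brc1cocc1Br | starting material
2 | (4-bromofuran-3-yl)lithium | [Li]c1cocc1Br | intermediate
3 | 4-bromofuran-3-carbaldehyde | O=Cc1cocc1Br | intermediate
4 | (4-bromofuran-3-yl)methanol | OCc1cocc1Br | intermediate
5 | tert-butyl[(4-bromofuran-3-yl)methoxy]dimethylsilane | CC(C)(C)[Si](C)(C)OCc1cocc1Br | intermediate
6 | [3-bromo-4-(tert-butyldimethylsilyloxymethyl)furan-2-yl]lithium | [Li]c1occ(CO[Si](C)(C)C(C)(C)C)c1Br | intermediate
7 | tert-butyl[(4-bromo-5-iodofuran-3-yl)methoxy]dimethylsilane | Ic1occ(CO[Si](C)(C)C(C)(C)C)c1Br | intermediate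
8 | (S)-1-(2,4,6-triisopropylphenyl)ethanol | C[C@H](O)c1c(C(C)C)cc(C(C)C)cc1C(C)C | starting material
9 | trichloroethene | ClC=C(Cl)Cl | starting material
10 | potassium (S)-1-(2,4,6-triisopropylphenyl)ethoxide | [K+].C[C@H]([O-])c1c(C(C)C)cc(C(C)C)cc1C(C)C | intermediate
11 | 2-{(1S)-1-[(E)-1,2-dichloroethenyloxy]ethyl}-1,3,5-triisopropylbenzene | C[C@H](O/C(Cl)=C\Cl)c1c(C(C)C)cc(C(C)C)cc1C(C)C | intermediate
12 | oxirane | C1CO1 | starting material
13 | lithium 2-[(1S)-1-(2,4,6-triisopropylphenyl)ethoxy]ethynide | [Li]C#CO[C@@H](C)c1c(C(C)C)cc(C(C)C)cc1C(C)C | intermediate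
14 | 4-[(1S)-1-(2,4,6-triisopropylphenyl)ethoxy]but-3-yn-1-ol | OCCC#CO[C@@H](C)c1c(C(C)C)cc(C(C)C)cc1C(C)C | intermediate
15 | (Z)-4-[(1S)-1-(2,4,6-triisopropylphenyl)ethoxy]but-3-en-1-ol | OCC/C=C\O[C@@H](C)c1c(C(C)C)cc(C(C)C)cc1C(C)C | intermediate
16 | (R)-2-methyloxirane | C[C@@H]1CO1 | starting material
17 | but-3-en-1-ylmagnesium bromide | C=CCC[Mg]Br | starting material
18 | (R)-hept-6-en-2-ol | C[C@@H](O)CCCC=C | intermediate
19 | (R)-hept-6-en-2-yl acetate | CC(=O)O[C@H](C)CCCC=C | intermediate
20 | 4,4,5,5-tetramethyl-2-vinyl-1,3,2-dioxaborolane | C=CB1OC(C)(C)C(C)(C)O1 | starting material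
21 | (R,E)-7-(4,4,5,5-tetramethyl-1,3,2-dioxaborolan-2-yl)hept-6-en-2-yl acetate | CC(=O)O[C@H](C)CCC/C=C/B1OC(C)(C)C(C)(C)O1 | intermediate
22 | tert-butyl 2-bromopropanoate (racemic) | CC(Br)C(=O)OC(C)(C)C | starting material
23 | (1-tert-butoxy-1-oxopropan-2-yl)triphenylphosphonium bromide | CC(C(=O)OC(C)(C)C)[P+](c1ccccc1)(c1ccccc1)c1ccccc1.[Br-] | intermediate
24 | tert-butyl 2-(triphenyl-λ5-phosphanylidene)propanoate | CC(C(=O)OC(C)(C)C)=P(c1ccccc1)(c1ccccc1)c1ccccc1 | intermediate
25 | tert-butyl{[4-bromo-5-({(Z)-4-[(1S)-1-(2,4,6-triisopropylphenyl)ethoxy]but-3-en-1-yl}oxy)furan-3-yl]methoxy}dimethylsilane | CC(C)(C)[Si](C)(C)OCc1coc(OCC/C=C\O[C@@H](C)c2c(C(C)C)cc(C(C)C)cc2C(C)C)c1Br | intermediate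
26 | bridged ketal cycloadduct: 7-bromo-6-[(tert-butyldimethylsilyloxy)methyl]-4-[(1S)-1-(2,4,6-triisopropylphenyl)ethoxy]-2,3,3a,4-tetrahydro-5H-5,7a-epoxy-1-benzofuran, the C4 ether and the C3a–C3 bond both exo (cis to the epoxy bridge) | BrC1=C(CO[Si](C)(C)C(C)(C)C)[C@H]2O[C@@]13OCC[C@@H]3[C@@H]2O[C@@H](C)c1c(C(C)C)cc(C(C)C)cc1C(C)C | intermediate
27 | coupled bridged ketal: as 26 with the bromine replaced by the (R,E)-6-acetoxyhept-1-enyl group | CC(=O)O[C@H](C)CCC/C=C/C1=C(CO[Si](C)(C)C(C)(C)C)[C@H]2O[C@@]13OCC[C@@H]3[C@@H]2O[C@@H](C)c1c(C(C)C)cc(C(C)C)cc1C(C)C | intermediate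
28 | (R,E)-7-{(4R,5S,6R)-3-[(tert-butyldimethylsilyloxy)methyl]-4-hydroxy-6-(2-hydroxyethyl)-1-oxo-5-[(1S)-1-(2,4,6-triisopropylphenyl)ethoxy]cyclohex-2-en-2-yl}hept-6-en-2-yl acetate (ring numbering of the overview) | CC(=O)O[C@H](C)CCC/C=C/C1=C(CO[Si](C)(C)C(C)(C)C)[C@@H](O)[C@@H](O[C@@H](C)c2c(C(C)C)cc(C(C)C)cc2C(C)C)[C@@H](CCO)C1=O | intermediate
29 | aldehyde: as 28 with the 6-(2-hydroxyethyl) group oxidised to 6-(2-oxoethyl) | CC(=O)O[C@H](C)CCC/C=C/C1=C(CO[Si](C)(C)C(C)(C)C)[C@@H](O)[C@@H](O[C@@H](C)c2c(C(C)C)cc(C(C)C)cc2C(C)C)[C@@H](CC=O)C1=O | intermediate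
30 | protected pestallic acid J: tert-butyl (E)-enoate with the C3 CH2OTBS ether and the C5 (S)-1-(2,4,6-triisopropylphenyl)ethyl ether, (4R,5S,6R) | CC(=O)O[C@H](C)CCC/C=C/C1=C(CO[Si](C)(C)C(C)(C)C)[C@@H](O)[C@@H](O[C@@H](C)c2c(C(C)C)cc(C(C)C)cc2C(C)C)[C@@H](C/C=C(\C)C(=O)OC(C)(C)C)C1=O | intermediate
31 | pestallic acid J, (4R,5S,6R) ring, (R)-acetate, both side-chain alkenes E | CC(=O)O[C@H](C)CCC/C=C/C1=C(CO)[C@@H](O)[C@@H](O)[C@@H](C/C=C(\C)C(=O)O)C1=O | target

## Step count and risks

Total step count: 17. Longest linear sequence: 10 steps (steps 1–3 and 11–17 from 3,4-dibromofuran; equally steps 4–6 and 11–17 from the chiral alcohol).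

Steps most likely to fail:

1. Step 12. The cycloaddition may be too slow at temperatures where cycloreversion and oxygen-assisted opening of the bridged ketal take over (ionisation of the bridge C1–O bond, then loss of the C6 proton, which erases the C6 stereocentre). Incomplete π-facial discrimination by the auxiliary is a second source of loss. The fallback turns the ring opening into the route and sets C6 later by substrate-controlled protonation. It sets out from 25, which is heated in toluene at 110 °C with a trace of pyridinium p-toluenesulfonate and molecular sieves until the cycloadduct has isomerised completely to the ring-opened bicyclic enol ether F1 (C1=C6 enol ether inside the dihydrofuran ring, free C4 hydroxyl). Suzuki–Miyaura coupling with 21 under the conditions of step 13 then gives the heptenyl enol ether F2. Aqueous acid hydrolysis of this enol ether under the conditions of step 14 should protonate C6 on the face opposite to the bulky C5 ether, and the fallback comes back to the route at 28.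

2. Step 11. Oxidative addition and alkoxide exchange at the electron-rich, ortho-substituted iodofuran may be slow, so that hydrodeiodination, halogen scrambling or decomposition of the acid- and air-sensitive alkoxyfuran competes. The fallback forms the same C–O bond by O-alkylation of a furanolate instead of cross-coupling. It sets out from 5, which is lithiated as in step 3 to 6, trapped with B(OMe)3 as the furylboronate F3 and oxidised in the same flask (NaBO3·4H2O, THF/H2O) to the butenolide F4. Alcohol 15 is converted into its mesylate F5 (MsCl, Et3N, CH2Cl2, 0 °C). Deprotonation of F4 with KN(SiMe3)2 in THF/DMPU with 18-crown-6 gives the potassium furanolate F6. O-Alkylation of this furanolate by the hard sulfonate, driven by aromatisation, comes back to the route at 25.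

3. Step 13. Oxidative addition and transmetalation at the tetrasubstituted bridge-alkene bromide, flanked by the quaternary ketal carbon, may be slow, with protodebromination or acetate hydrolysis under the aqueous base as competing processes. The fallback postpones the coupling until after ring opening. It sets out from 26, which is hydrolysed under the conditions of step 14 to the α-bromoenone F7. This activated electrophile is coupled with 21 under base-free conditions (Pd2(dba)3, AsPh3, Ag2O, THF/H2O, rt), and the fallback comes back to the route at 28.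

Further compounds
F1 | step 12 | ring-opened enol ether: 7-bromo-6-[(tert-butyldimethylsilyloxy)methyl]-4-[(1S)-1-(2,4,6-triisopropylphenyl)ethoxy]-2,3,4,5-tetrahydro-1-benzofuran-5-ol, ether and hydroxyl cis | BrC1=C(CO[Si](C)(C)C(C)(C)C)[C@@H](O)[C@@H](O[C@@H](C)c2c(C(C)C)cc(C(C)C)cc2C(C)C)C2=C1OCC2
F2 | step 12 | heptenyl enol ether: as F1 with the bromine replaced by the (R,E)-6-acetoxyhept-1-enyl group | CC(=O)O[C@H](C)CCC/C=C/C1=C(CO[Si](C)(C)C(C)(C)C)[C@@H](O)[C@@H](O[C@@H](C)c2c(C(C)C)cc(C(C)C)cc2C(C)C)C2=C1OCC2
F3 | step 11 | dimethyl [3-bromo-4-(tert-butyldimethylsilyloxymethyl)furan-2-yl]boronate | COB(OC)c1occ(CO[Si](C)(C)C(C)(C)C)c1Br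
F4 | step 11 | 3-bromo-4-[(tert-butyldimethylsilyloxy)methyl]furan-2(5H)-one | O=C1OCC(CO[Si](C)(C)C(C)(C)C)=C1Br
F5 | step 11 | (Z)-4-[(1S)-1-(2,4,6-triisopropylphenyl)ethoxy]but-3-en-1-yl methanesulfonate | CS(=O)(=O)OCC/C=C\O[C@@H](C)c1c(C(C)C)cc(C(C)C)cc1C(C)C
F6 | step 11 | potassium 3-bromo-4-[(tert-butyldimethylsilyloxy)methyl]furan-2-olate | [K+].[O-]c1occ(CO[Si](C)(C)C(C)(C)C)c1Br
F7 | step 13 | α-bromoenone: (4R,5S,6R)-2-bromo-3-[(tert-butyldimethylsilyloxy)methyl]-4-hydroxy-6-(2-hydroxyethyl)-5-[(1S)-1-(2,4,6-triisopropylphenyl)ethoxy]cyclohex-2-en-1-one | BrC1=C(CO[Si](C)(C)C(C)(C)C)[C@@H](O)[C@@H](O[C@@H](C)c2c(C(C)C)cc(C(C)C)cc2C(C)C)[C@@H](CCO)C1=O
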